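All runs are simulated for substances that don't exist; the scatter is artificial.

The constants for this flask must be read from two earlier runs, whose substrate columns fall roughly like first-order lags.

| setting | west | south | winter | dawn |
|---|---|---|---|---|
| substrate | 42 mM | 66 mM | 30 mM | 30 mM |
| temperature | 20 °C | 32 °C | 25 °C | 40 °C |
| remark | run made earlier | run made earlier |  |  |
| time |  |  | 8.0 min | 8.0 min |

| run | time / min | intermediate C / % | substrate / % | target / % | intermediate B / % | intermediate A / % | side product A / % |
|---|---|---|---|---|---|---|---|
| west | 1.33 | 2 | 89 | 0 | 10 | 7 | 0 |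
| west | 3.00 | 3 | 75 | 1 | 11 | 11 | 0 |
| west | 6.00 | 4 | 54 | 0 | 16 | 15 | 4 |
| west | 10.0 | 13 | 40 | 0 | 21 | 18 | 1 |
| south | 2.50 | 16 | 37 | 0 | 18 | 21 | 6 |
| south | 5.00 | 26 | 20 | 0 | 17 | 21 | 13 |
| south | 8.00 | 30 | 10 | 0 | 9 | 14 | 32 |
| south | 10.0 | 24 | 11 | 3 | 5 | 14 | 47 |

(readings scatter by 2 percentage points)

- the earlier runs were read with a standard deviation of 2 percentage points

1. which of these there is most of at the end, counted by the substrate in it, winter (substrate / intermediate A / side product A / intermediate B / intermediate C)
2. which of these there is most of at the end, counted by the substrate in it, dawn (substrate / intermediate A / side product A / intermediate B / intermediate C)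
3. how much there is at the end of the one of these that leads, in percent of the substrate charged: winter
4. how much there is at the end of the one of these that leads, in percent of the substrate charged: dawn

West keeps 40% of its substrate at 10.0 min, so its apparent first-order constant is 0.0916 min⁻¹. South keeps 20% at 5.00 min, so its constant is 0.322 min⁻¹. The charges of west and south differ too, but reading their whole difference as temperature, a straight line for ln k gives 0.155 min⁻¹ for winter and 0.744 min⁻¹ for dawn. Winter's 1.24 and dawn's 5.95 are readings of the clock, the number of substrate time constants elapsed, and c(substrate) is taken to fall as exp(−clock).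

Winter should therefore keep 29.0% substrate. West, at clock 0.916, reads intermediate B highest of the intermediates at 21%, and south, at clock 1.61, reads intermediate C highest of them at 26%; both are less than that, so substrate should lead winter.

South's last reading, at clock 3.22, has side product A ahead with 47%. The part of south not yet side product A fell from 68.0% to 53.0% over its last two readings, which reads as 0.387 per unit of clock. Dawn's further 2.73 units, at that pace, leave about 18.4% unfinished, so this reckoning puts side product A near 81.6% in dawn.

The forecast says substrate at 30% (23% to 37%) for winter and side product A at 70% (50% to 86%) for dawn, the latter trimmed “for the lower concentration, possible bimolecular steps and some leakage to target”. The reckoning here stands higher for dawn.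

Winter gives substrate at 28.8%, and dawn gives side product A at 82.7%, 13 points above the forecast.

    substrate ⇌ intermediate A (K = 0.932, k = 0.0707 min⁻¹, Ea = 82.0 kJ mol⁻¹, ΔH = −27.0 kJ mol⁻¹)
    substrate → intermediate B (k = 0.111 min⁻¹, Ea = 98.0 kJ mol⁻¹)
    intermediate B → target (k = 0.00732 min⁻¹, Ea = 87.0 kJ mol⁻¹)
    intermediate B → intermediate C (k = 0.187 min⁻¹, Ea = 96.0 kJ mol⁻¹)
    intermediate C → side product A (k = 0.0883 min⁻¹, Ea = 95.0 kJ mol⁻¹)
    substrate + target → side product B (k = 10.5 M⁻¹ min⁻¹, Ea = 66.0 kJ mol⁻¹)
    (constants at 25 °C)

Winter's 28.8% of substrate stands against the clock's 29.0%. Dawn holds 1.80% substrate beside 2.20% intermediate A, where the clock gave 0.261% substrate. A neighbour, dawn stopped at 3.0 min, reads 2.23 on the clock, which gives 10.8% substrate. That neighbour holds 11.1% substrate.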